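The amounts in the red flask, target and substrate as fractions of the charge, together with those of the cooler green run, were what I had for choosing among the moves at 8.0 d.

| flask | substrate | temperature | remark | time |
|---|---|---|---|---|
| red | 0.50 M | 60 °C | the very flask that is asked about, followed so far |  |
| green | 0.50 M | 45 °C | run made earlier |  |
| flask | 0.50 M | 60 °C |  | 8.0 d |

| run | time / d | target / % | substrate / % |
|---|---|---|---|
| red | 0.417 | 73.5 | 9.8 |
| red | 1.25 | 65.7 | 5.3 |
| red | 2.00 | 60.0 | 4.5 |
| red | 3.00 | 53.7 | 3.1 |
| red | 5.00 | 48.3 | 2.0 |
| green | 0.833 | 78.1 | 15.1 |
| green | 2.50 | 80.3 | 5.1 |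
| green | 4.00 | 75.8 | 2.0 |
| green | 6.00 | 70.9 | 2.4 |
| green | 10.0 | 59.3 | 1.8 |

(each reading ± 0.5 percentage points)

- larch: at 8.0 d raise the temperature by 25 K, then wait 4.0 d
- ash: at 8.0 d take out 90% of the target then present, then wait 4.0 d
- oak: change nothing and wait 4.0 d more
- maple: at 8.0 d add substrate, 50.0% of the amount charged, then wait 4.0 d

- target, in percent of the substrate first charged, at 8.0 d
- what to do for the largest gain in target; "none" if nothing gains more than 2 percentage points (larch / ash / oak / maple / none)
- target present, with what was taken out counted in, in percent of the substrate first charged, after ash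
- target present, with what was taken out counted in, in percent of the substrate first charged, after maple

- percent here means substrate units held: one target counts as two
- what is taken out of target is counted as made
- the numbers in the tables scatter by 0.5 percentage points (one standard deviation)
- additions bring no volume worth counting

Red's target fell at 0.0630 d⁻¹ of the charge between 2.00 d and 3.00 d, then at 0.0270 d⁻¹ up to 5.00 d. Drawing that fall as a straight line against the target, I read its slope as a relaxation rate, 0.615 d⁻¹, and its zero as the standing level, 46.6%, the share of the flask's material that stays target once the fall stops. That put the flask at 46.9% at 8.0 d, leaving oak 0.30 percentage points to lose. Read as a share, with 0.0853 of each gap still open after 4.0 d, the level gave 72.2% for maple and 67.2% for ash, with the target taken out counted.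

Turned round, the question was what larch needed. To beat maple it had to carry the level above 72.2%; taking the logarithm of missing over target as straight in reciprocal temperature, that asked for a green level no higher than 29.5%. Green fell at 0.0290 d⁻¹ over its last interval, so a level even that low required 0.0357 d⁻¹ over the interval before, yet the readings, each with 0.5 points of scatter, showed less, 0.0245 d⁻¹. I read from that a green level lower still, and I chose larch, where the forecast, with 44% of target at 8.0 d, 57% after ash and 70% after maple, chose maple and wrote “larch only speeds the relaxation while probably lowering or barely moving the plateau”.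

The flask gave 45.3%, and larch gained 43 points, against 25 points for maple and 20 points for ash, which ended at 69.9% and 64.9%.

    2 substrate → target (k = 0.830 L mol⁻¹ h⁻¹, Ea = 68.0 kJ mol⁻¹)
    target ⇌ isomer of the product (K = 1.20, k = 0.0130 h⁻¹, Ea = 113 kJ mol⁻¹, ΔH = −90.0 kJ mol⁻¹)
    substrate ⇌ dormant form (K = 0.980, k = 0.0520 h⁻¹, Ea = 114 kJ mol⁻¹, ΔH = −69.0 kJ mol⁻¹)
    (constants at 60 °C)

The relaxation half-life of target and isomer of the product by that step alone, both ways together, 1.21 d, is short against 8.0 d, and the flask at 8.0 d held 45.3% of target beside 51.9% of isomer of the product, with target still 45.3% at 80.0 d, beside the 46.6% I had read as the standing level. A neighbour flask, the same but charged with 2.0 M of substrate, stood at 8.0 d at 45.9% of target, 0.70 points under that reading.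

All runs are calculated on assumed constants, and the scatter is random.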